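**Assumption:** the SMILES is read as the (7S,8S)-threo isomer (neolignan numbering), and 4-allyl-2,6-dimethoxyphenol (methoxyeugenol) and (R)-4-benzyl-2-oxazolidinone are taken as commercial.

**Retrosynthetic overview**
1. Target 17 ⇐ TIPS ether 16 (desilylation) ⇐ C9 methyl from CH2OTs ⇐ CH2OH ⇐ imide carbonyl (reductive auxiliary removal).
2. C7–OMe ⇐ C7–OH by O-methylation with retention.
3. C7–C8 bond ⇐ Evans syn glycolate aldol of O-TIPS-vanillin 9 with N-(aryloxyacetyl)-(R)-4-benzyloxazolidinone 7; this sets both stereocentres (syn aldol = threo neolignan).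
4. Imide 7 ⇐ aryloxyacetic acid 4 ⇐ methoxyeugenol 1 + ethyl bromoacetate 2.
5. No ring is formed in the route; both arenes and the oxazolidinone ring are bought.

**Route**

Step 1
Reactants: 1 4-allyl-2,6-dimethoxyphenol; 2 ethyl bromoacetate
Product: 3 ethyl 2-(4-allyl-2,6-dimethoxyphenoxy)acetate
Conditions: K2CO3, acetone, reflux
Reagents that add atoms: none
Why: Williamson ether synthesis, an SN2 reaction of the phenoxide on a reactive α-bromo ester under conditions too mild to isomerise the allyl group.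

Step 2
Reactants: 3 ethyl 2-(4-allyl-2,6-dimethoxyphenoxy)acetate
Product: 4 2-(4-allyl-2,6-dimethoxyphenoxy)acetic acid
Conditions: LiOH·H2O, THF/H2O, rt; then 1 M HCl
Reagents that add atoms: lithium hydroxide, [Li+].[OH-]
Why: Ester saponification (BAc2) at room temperature leaves the aryl ethers and the allyl group untouched.

Step 3
Reactants: 4 2-(4-allyl-2,6-dimethoxyphenoxy)acetic acid; 5 (R)-4-benzyl-2-oxazolidinone
Product: 7 (R)-4-benzyl-3-[(4-allyl-2,6-dimethoxyphenoxy)acetyl]oxazolidin-2-one, via mixed pivalic anhydride 6 (not isolated)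
Conditions: PivCl, Et3N, THF, −20 °C; then LiCl, 5, −20 °C → rt
Reagents that add atoms: pivaloyl chloride, CC(C)(C)C(=O)Cl (its acyl group stands in intermediate 6 only)
Why: Mixed-anhydride N-acylation, in which the LiCl-activated oxazolidinone attacks the less hindered acyl carbon of the pivalic anhydride.

Step 4
Reactants: 8 vanillin (4-hydroxy-3-methoxybenzaldehyde)
Product: 9 3-methoxy-4-(triisopropylsilyloxy)benzaldehyde
Conditions: TIPSCl, imidazole, DMF, rt
Reagents that add atoms: triisopropylsilyl chloride, CC(C)[Si](Cl)(C(C)C)C(C)C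
Why: Phenol silylation gives a bulky aryl silyl ether that survives boron enolates, hydrides and alkylating agents and is later removed by fluoride without acid or hydrogenation.

Step 5
Reactants: 7 (R)-4-benzyl-3-[(4-allyl-2,6-dimethoxyphenoxy)acetyl]oxazolidin-2-one; 9 3-methoxy-4-(triisopropylsilyloxy)benzaldehyde
Product: 12 (R)-4-benzyl-3-[(2R,3S)-2-(4-allyl-2,6-dimethoxyphenoxy)-3-hydroxy-3-(3-methoxy-4-triisopropylsilyloxyphenyl)propanoyl]oxazolidin-2-one, via (Z)-dibutylboron enolate 10 (not isolated), via dibutylboron aldolate 11 (not isolated)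
Conditions: Bu2BOTf, i-Pr2NEt, CH2Cl2, −78 → 0 °C; 9, −78 → 0 °C; pH 7 buffer, MeOH, 30% H2O2, 0 °C
Reagents that add atoms: dibutylboron triflate, CCCCB(CCCC)OS(=O)(=O)C(F)(F)F (its Bu2B group stands in intermediates 10 and 11 only)
Why: Evans syn glycolate aldol, in which the Z-boron enolate reacts through a Zimmerman–Traxler chair (2,3-syn) and the dipole-opposed (R)-benzyl auxiliary blocks one enolate face, setting both new centres as (2R,3S), which is the 7S,8S-threo arrangement of the target.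

Step 6
Reactants: 12 the syn aldol adduct
Product: 13 (R)-4-benzyl-3-[(2R,3S)-2-(4-allyl-2,6-dimethoxyphenoxy)-3-methoxy-3-(3-methoxy-4-triisopropylsilyloxyphenyl)propanoyl]oxazolidin-2-one
Conditions: Me3OBF4, Proton-sponge, 4 Å MS, CH2Cl2, 0 °C → rt
Reagents that add atoms: trimethyloxonium tetrafluoroborate, C[O+](C)C.F[B-](F)(F)F
Why: Meerwein-salt O-methylation alkylates the hydroxyl oxygen without breaking the C7–O bond (retention), and the non-nucleophilic weak base avoids retro-aldol cleavage and α-epimerisation.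

Step 7
Reactants: 13 the β-methoxy imide
Product: 14 (2S,3S)-2-(4-allyl-2,6-dimethoxyphenoxy)-3-methoxy-3-(3-methoxy-4-triisopropylsilyloxyphenyl)propan-1-ol
Conditions: LiBH4, MeOH (1 equiv), THF, 0 °C
Reagents that add atoms: none
Why: Reductive cleavage of the N-acyloxazolidinone by hydride attack at the exocyclic carbonyl gives the primary alcohol and frees the auxiliary; no stereocentre is touched, and the C2 descriptor changes from R to S only through CIP priorities.

Step 8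
Reactants: 14 the primary alcohol
Product: 15 (2S,3S)-2-(4-allyl-2,6-dimethoxyphenoxy)-3-methoxy-3-(3-methoxy-4-triisopropylsilyloxyphenyl)propyl 4-methylbenzenesulfonate
Conditions: TsCl, Et3N, DMAP (cat.), CH2Cl2, 0 °C → rt
Reagents that add atoms: p-toluenesulfonyl chloride, Cc1ccc(cc1)S(Cl)(=O)=O
Why: Sulfonylation of the only free hydroxyl activates C9 for deoxygenation.

Step 9
Reactants: 15 the primary tosylate
Product: 16 [4-[(1S,2S)-2-(4-allyl-2,6-dimethoxyphenoxy)-1-methoxypropyl]-2-methoxyphenoxy]triisopropylsilane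
Conditions: LiEt3BH, THF, 0 °C → rt; H2O quench
Reagents that add atoms: none
Why: SN2 hydride displacement of the primary tosylate by Super-Hydride turns CH2OTs into the C9 methyl group, while the terminal alkene, the ethers and both stereocentres are inert to nucleophilic hydride.

Step 10
Reactants: 16 the TIPS-protected neolignan
Product: 17 4-[(1S,2S)-2-(4-allyl-2,6-dimethoxyphenoxy)-1-methoxypropyl]-2-methoxyphenol (target)
Conditions: TBAF, AcOH (1:1), THF, 0 °C
Reagents that add atoms: none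
Why: Fluoride-mediated desilylation of the aryl silyl ether, buffered with acetic acid so the p-hydroxybenzylic methyl ether cannot ionise or epimerise through a quinone methide.

**Compound list**
1 | 4-allyl-2,6-dimethoxyphenol (methoxyeugenol) | C=CCc1cc(OC)c(O)c(OC)c1 | starting material
2 | ethyl bromoacetate | CCOC(=O)CBr | starting material
3 | ethyl 2-(4-allyl-2,6-dimethoxyphenoxy)acetate | C=CCc1cc(OC)c(OCC(=O)OCC)c(OC)c1 | intermediate
4 | 2-(4-allyl-2,6-dimethoxyphenoxy)acetic acid | C=CCc1cc(OC)c(OCC(=O)O)c(OC)c1 | intermediate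
5 | (R)-4-benzyl-2-oxazolidinone | O=C1N[C@H](Cc2ccccc2)CO1 | starting material
6 | 2-(4-allyl-2,6-dimethoxyphenoxy)acetic pivalic anhydride (not isolated) | C=CCc1cc(OC)c(OCC(=O)OC(=O)C(C)(C)C)c(OC)c1 | intermediate
7 | (R)-4-benzyl-3-[(4-allyl-2,6-dimethoxyphenoxy)acetyl]oxazolidin-2-one | C=CCc1cc(OC)c(OCC(=O)N2C(=O)OC[C@H]2Cc2ccccc2)c(OC)c1 | intermediate
8 | vanillin | COc1cc(C=O)ccc1O | starting material
9 | 3-methoxy-4-(triisopropylsilyloxy)benzaldehyde | COc1cc(C=O)ccc1O[Si](C(C)C)(C(C)C)C(C)C | intermediate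
10 | (Z)-dibutylboron enolate of 7, with aryloxy and OBBu2 cis (not isolated) | C=CCc1cc(OC)c(O/C=C(\OB(CCCC)CCCC)N2C(=O)OC[C@H]2Cc2ccccc2)c(OC)c1 | intermediate
11 | O-dibutylboron aldolate of 12 (not isolated) | C=CCc1cc(OC)c(O[C@@H](C(=O)N2C(=O)OC[C@H]2Cc2ccccc2)[C@@H](OB(CCCC)CCCC)c2ccc(O[Si](C(C)C)(C(C)C)C(C)C)c(OC)c2)c(OC)c1 | intermediate
12 | (R)-4-benzyl-3-[(2R,3S)-2-(4-allyl-2,6-dimethoxyphenoxy)-3-hydroxy-3-(3-methoxy-4-triisopropylsilyloxyphenyl)propanoyl]oxazolidin-2-one | C=CCc1cc(OC)c(O[C@@H](C(=O)N2C(=O)OC[C@H]2Cc2ccccc2)[C@@H](O)c2ccc(O[Si](C(C)C)(C(C)C)C(C)C)c(OC)c2)c(OC)c1 | intermediate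
13 | (R)-4-benzyl-3-[(2R,3S)-2-(4-allyl-2,6-dimethoxyphenoxy)-3-methoxy-3-(3-methoxy-4-triisopropylsilyloxyphenyl)propanoyl]oxazolidin-2-one | C=CCc1cc(OC)c(O[C@@H](C(=O)N2C(=O)OC[C@H]2Cc2ccccc2)[C@@H](OC)c2ccc(O[Si](C(C)C)(C(C)C)C(C)C)c(OC)c2)c(OC)c1 | intermediate
14 | (2S,3S)-2-(4-allyl-2,6-dimethoxyphenoxy)-3-methoxy-3-(3-methoxy-4-triisopropylsilyloxyphenyl)propan-1-ol | C=CCc1cc(OC)c(O[C@@H](CO)[C@@H](OC)c2ccc(O[Si](C(C)C)(C(C)C)C(C)C)c(OC)c2)c(OC)c1 | intermediate
15 | (2S,3S)-2-(4-allyl-2,6-dimethoxyphenoxy)-3-methoxy-3-(3-methoxy-4-triisopropylsilyloxyphenyl)propyl 4-methylbenzenesulfonate | C=CCc1cc(OC)c(O[C@@H](COS(=O)(=O)c2ccc(C)cc2)[C@@H](OC)c2ccc(O[Si](C(C)C)(C(C)C)C(C)C)c(OC)c2)c(OC)c1 | intermediate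
16 | [4-[(1S,2S)-2-(4-allyl-2,6-dimethoxyphenoxy)-1-methoxypropyl]-2-methoxyphenoxy]triisopropylsilane | C=CCc1cc(OC)c(O[C@@H](C)[C@@H](OC)c2ccc(O[Si](C(C)C)(C(C)C)C(C)C)c(OC)c2)c(OC)c1 | intermediate
17 | 4-[(1S,2S)-2-(4-allyl-2,6-dimethoxyphenoxy)-1-methoxypropyl]-2-methoxyphenol | C=CCc1cc(OC)c(O[C@@H](C)[C@@H](OC)c2ccc(O)c(OC)c2)c(OC)c1 | target

**Totals**
Total step count: 10. Longest linear sequence: 9 steps (steps 1, 2, 3, 5, 6, 7, 8, 9, 10 from compound 1); step 4 is a one-step side branch.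

**Three steps most likely to fail, with fallbacks**

Step 5 (aldol: the electron-rich aldehyde and the hindered aryloxy enolate may give low conversion or eroded syn selectivity). The fallback sets out from acid 4 and comes back at alcohol 14. Acid 4 is coupled with (R)-4-benzylthiazolidine-2-thione (EDC·HCl, DMAP, CH2Cl2) to give (R)-4-benzyl-3-[(4-allyl-2,6-dimethoxyphenoxy)acetyl]thiazolidine-2-thione F1. A titanium-mediated aldol of F1 with aldehyde 9 (TiCl4, i-Pr2NEt, NMP, CH2Cl2, 0 → −78 °C, non-chelated Evans-syn mode) gives the (2R,3S) syn adduct F2. Because the thione sulfur would be alkylated by a methylating agent, the easily displaced auxiliary is removed first with MeOH/imidazole at rt, giving the β-hydroxy methyl ester F3. This is O-methylated (Me3OBF4, Proton-sponge) to the β-methoxy methyl ester F4, and LiBH4 reduction of F4 gives 14.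

Step 6 (methylation of a hindered benzylic hydroxyl next to the aryloxy centre may stall, or the aldol adduct may revert). The fallback sets out from 12 and comes back at 16. LiBH4 (MeOH, THF, 0 °C) reduces 12 to the (1S,2S)-1,3-diol F5. The primary hydroxyl is tosylated selectively (TsCl, Et3N, cat. DMAP, 0 °C) to give the hydroxy tosylate F6. LiEt3BH in THF at 0 °C then gives the C9-methyl benzylic alcohol F7, which is no longer prone to retro-aldol. F7 is methylated as its alkoxide (NaH, MeI, THF, 0 °C), again with retention, to give 16.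

Step 9 (hydride may attack sulfur and return alcohol 14, or react slowly at the β-branched carbon). The fallback sets out from 14 and comes back at 16. Alcohol 14 is converted by Appel-type iodination (PPh3, I2, imidazole, CH2Cl2, 0 °C → rt) into the primary iodide F8, which has no S–O bond to cleave and a better leaving group. F8 is reduced by SN2 hydride transfer with NaBH4 in DMSO at rt–40 °C to give 16. Radical or dissolving-metal reduction is avoided because the β-aryloxy group would be eliminated.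

**Further compounds**
F1 | step 5 | (R)-4-benzyl-3-[(4-allyl-2,6-dimethoxyphenoxy)acetyl]thiazolidine-2-thione | C=CCc1cc(OC)c(OCC(=O)N2C(=S)SC[C@H]2Cc2ccccc2)c(OC)c1
F2 | step 5 | (R)-4-benzyl-3-[(2R,3S)-2-(4-allyl-2,6-dimethoxyphenoxy)-3-hydroxy-3-(3-methoxy-4-triisopropylsilyloxyphenyl)propanoyl]thiazolidine-2-thione | C=CCc1cc(OC)c(O[C@@H](C(=O)N2C(=S)SC[C@H]2Cc2ccccc2)[C@@H](O)c2ccc(O[Si](C(C)C)(C(C)C)C(C)C)c(OC)c2)c(OC)c1
F3 | step 5 | methyl (2R,3S)-2-(4-allyl-2,6-dimethoxyphenoxy)-3-hydroxy-3-(3-methoxy-4-triisopropylsilyloxyphenyl)propanoate | C=CCc1cc(OC)c(O[C@@H](C(=O)OC)[C@@H](O)c2ccc(O[Si](C(C)C)(C(C)C)C(C)C)c(OC)c2)c(OC)c1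
F4 | step 5 | methyl (2R,3S)-2-(4-allyl-2,6-dimethoxyphenoxy)-3-methoxy-3-(3-methoxy-4-triisopropylsilyloxyphenyl)propanoate | C=CCc1cc(OC)c(O[C@@H](C(=O)OC)[C@@H](OC)c2ccc(O[Si](C(C)C)(C(C)C)C(C)C)c(OC)c2)c(OC)c1
F5 | step 6 | (1S,2S)-2-(4-allyl-2,6-dimethoxyphenoxy)-1-(3-methoxy-4-triisopropylsilyloxyphenyl)propane-1,3-diol | C=CCc1cc(OC)c(O[C@@H](CO)[C@@H](O)c2ccc(O[Si](C(C)C)(C(C)C)C(C)C)c(OC)c2)c(OC)c1
F6 | step 6 | (2S,3S)-2-(4-allyl-2,6-dimethoxyphenoxy)-3-hydroxy-3-(3-methoxy-4-triisopropylsilyloxyphenyl)propyl 4-methylbenzenesulfonate | C=CCc1cc(OC)c(O[C@@H](COS(=O)(=O)c2ccc(C)cc2)[C@@H](O)c2ccc(O[Si](C(C)C)(C(C)C)C(C)C)c(OC)c2)c(OC)c1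
F7 | step 6 | (1S,2S)-2-(4-allyl-2,6-dimethoxyphenoxy)-1-(3-methoxy-4-triisopropylsilyloxyphenyl)propan-1-ol | C=CCc1cc(OC)c(O[C@@H](C)[C@@H](O)c2ccc(O[Si](C(C)C)(C(C)C)C(C)C)c(OC)c2)c(OC)c1
F8 | step 9 | [4-[(1S,2R)-2-(4-allyl-2,6-dimethoxyphenoxy)-3-iodo-1-methoxypropyl]-2-methoxyphenoxy]triisopropylsilane | C=CCc1cc(OC)c(O[C@@H](CI)[C@@H](OC)c2ccc(O[Si](C(C)C)(C(C)C)C(C)C)c(OC)c2)c(OC)c1
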